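Assumption: the target has no stereocentre and no stereogenic double bond, so no stereocontrol is needed; the stereocentres in 3, 4 and 5 are racemic and are erased in step 2. The route is designed from known reaction classes and has not been run.

**Retrosynthetic overview**
1. Target ⇒ (global hydrogenolysis) its benzyl ester/benzyl ether ⇒ (depside C–O bond) benzyl olivetolate with free 4-OH plus 2-O-benzyl-everninic acid.
2. Benzyl olivetolate ⇒ methyl olivetolate by MOM protection, saponification, benzylation and MOM removal, so that no free β-resorcylic acid meets hot base.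
3. Methyl olivetolate ⇒ (oxidative aromatisation) methyl 2,4-dioxo-6-pentylcyclohexanecarboxylate ⇒ intermolecular Michael addition of dimethyl malonate to (E)-non-3-en-2-one, then Dieckmann closure (key C–C bond).
4. 2-O-Benzyl-everninic acid ⇒ commercial methyl orsellinate by 4-O-methylation, 2-O-benzylation and saponification.
5. Ring order: only the olivetolate carbocycle is built (Michael/Dieckmann, then aromatised); the everninate ring is bought intact; the two arenes are joined last through the ester.

**Route**

Step 1
Reactants: 1 dimethyl malonate; 2 (E)-non-3-en-2-one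
Product: 4 methyl 2,4-dioxo-6-pentylcyclohexane-1-carboxylate (racemic; enolised β-diketone), via malonate Michael adduct 3 (not isolated)
Conditions: NaOMe (1.1 equiv), MeOH, reflux, 3 h; then aq. HCl, 0 °C
Reagents that add atoms: none
Why: The malonate anion adds 1,4 to the enone (intermolecular Michael addition, key C–C bond) and the methyl-ketone enolate then closes onto one ester (Dieckmann/Claisen condensation), driven by the stabilised β-diketone enolate; the two new stereocentres are racemic and disappear in step 2.

Step 2
Reactants: 4 methyl 2,4-dioxo-6-pentylcyclohexane-1-carboxylate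
Product: 6 methyl 2,4-dihydroxy-6-pentylbenzoate (methyl olivetolate), via 3-bromo dione 5 (not isolated)
Conditions: Br2 (1.0 equiv), DMF, 0 °C, then 80 °C
Reagents that add atoms: none
Why: C-bromination of the enolised β-diketone followed by thermal dehydrobromination and tautomerisation (oxidative aromatisation) gives the resorcylate and leaves the ester untouched.

Step 3
Reactants: 6 methyl 2,4-dihydroxy-6-pentylbenzoate
Product: 7 methyl 2,4-bis(methoxymethoxy)-6-pentylbenzoate
Conditions: NaH (2.4 equiv), MOMCl (2.4 equiv), DMF, 0 °C → rt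
Reagents that add atoms: chloromethyl methyl ether (MOMCl), COCCl
Why: Williamson-type O-alkylation of both sodium phenoxides (MOM protection); NaH also deprotonates the hydrogen-bonded 2-OH.

Step 4
Reactants: 7 methyl 2,4-bis(methoxymethoxy)-6-pentylbenzoate
Product: 8 2,4-bis(methoxymethoxy)-6-pentylbenzoic acid
Conditions: KOH (5 equiv), DMSO/H2O 4:1, 90 °C; then 1 M HCl to pH 4, 0 °C
Reagents that add atoms: potassium hydroxide, [K+].[OH-]
Why: Saponification of the di-ortho-substituted ester with poorly solvated hydroxide in DMSO; with both phenols masked as base-stable acetals the decarboxylation pathway of free β-resorcylic acids is closed.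

Step 5
Reactants: 8 2,4-bis(methoxymethoxy)-6-pentylbenzoic acid
Product: 9 benzyl 2,4-bis(methoxymethoxy)-6-pentylbenzoate
Conditions: BnBr (1.2 equiv), K2CO3 (1.5 equiv), DMF, rt
Reagents that add atoms: benzyl bromide, BrCc1ccccc1
Why: SN2 O-alkylation of the carboxylate is insensitive to the steric shielding of the carbonyl carbon.

Step 6
Reactants: 9 benzyl 2,4-bis(methoxymethoxy)-6-pentylbenzoate
Product: 10 benzyl 2,4-dihydroxy-6-pentylbenzoate (benzyl olivetolate)
Conditions: conc. HCl (cat.), MeOH, 45 °C
Reagents that add atoms: none
Why: Acid-catalysed acetal cleavage (transacetalisation to methanol) frees both phenols, while the hindered benzyl ester does not transesterify under these mild conditions.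

Step 7
Reactants: 11 methyl 2,4-dihydroxy-6-methylbenzoate (methyl orsellinate)
Product: 12 methyl 2-hydroxy-4-methoxy-6-methylbenzoate (methyl everninate)
Conditions: MeI (1.1 equiv), K2CO3 (1.1 equiv), acetone, reflux
Reagents that add atoms: iodomethane, CI
Why: Selective Williamson etherification of the more acidic, non-chelated 4-OH; the 2-OH is hydrogen-bonded to the ester carbonyl and reacts far more slowly with one equivalent of MeI.

Step 8
Reactants: 12 methyl 2-hydroxy-4-methoxy-6-methylbenzoate
Product: 13 methyl 2-(benzyloxy)-4-methoxy-6-methylbenzoate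
Conditions: BnBr (1.3 equiv), K2CO3 (2 equiv), DMF, 70 °C
Reagents that add atoms: benzyl bromide, BrCc1ccccc1
Why: Williamson benzylation of the chelated phenol goes to completion under more forcing conditions in DMF.

Step 9
Reactants: 13 methyl 2-(benzyloxy)-4-methoxy-6-methylbenzoate
Product: 14 2-(benzyloxy)-4-methoxy-6-methylbenzoic acid
Conditions: KOH (5 equiv), DMSO/H2O 4:1, 90 °C; then 1 M HCl, 0 °C
Reagents that add atoms: potassium hydroxide, [K+].[OH-]
Why: Saponification of the hindered ester with KOH in DMSO; the benzyl and methyl aryl ethers are stable to base.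

Step 10
Reactants: 14 2-(benzyloxy)-4-methoxy-6-methylbenzoic acid; 10 benzyl 2,4-dihydroxy-6-pentylbenzoate
Product: 16 benzyl 4-{[2-(benzyloxy)-4-methoxy-6-methylbenzoyl]oxy}-2-hydroxy-6-pentylbenzoate, via mixed trifluoroacetic anhydride 15 (not isolated)
Conditions: TFAA (4 equiv), toluene, rt
Reagents that add atoms: none
Why: Mixed-anhydride esterification: TFAA activates the hindered acid, which acylates the free 4-OH, while the 2-OH is chelated to the benzyl ester carbonyl and sterically flanked.

Step 11
Reactants: 16 benzyl 4-{[2-(benzyloxy)-4-methoxy-6-methylbenzoyl]oxy}-2-hydroxy-6-pentylbenzoate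
Product: 17 4-[(2-hydroxy-4-methoxy-6-methylbenzoyl)oxy]-2-hydroxy-6-pentylbenzoic acid (target)
Conditions: H2 (1 atm), 10% Pd/C, EtOAc, rt
Reagents that add atoms: none
Why: Catalytic hydrogenolysis cleaves the benzyl ester and the benzyl ether under neutral conditions at room temperature, which leave the aryl ester link intact and avoid decarboxylation.

**Compound list**
1 | dimethyl malonate | COC(=O)CC(=O)OC | starting material
2 | (E)-non-3-en-2-one | CCCCC/C=C/C(C)=O | starting material
3 | dimethyl 2-(2-oxononan-4-yl)propanedioate (racemic Michael adduct) | CCCCCC(CC(C)=O)C(C(=O)OC)C(=O)OC | intermediate (not isolated)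
4 | methyl 2,4-dioxo-6-pentylcyclohexane-1-carboxylate (racemic, drawn as the diketo tautomer, exists mainly as the enol) | CCCCCC1CC(=O)CC(=O)C1C(=O)OC | intermediate
5 | methyl 3-bromo-2,4-dioxo-6-pentylcyclohexane-1-carboxylate (stereoisomer mixture) | CCCCCC1CC(=O)C(Br)C(=O)C1C(=O)OC | intermediate (not isolated)
6 | methyl 2,4-dihydroxy-6-pentylbenzoate (methyl olivetolate) | CCCCCc1cc(O)cc(O)c1C(=O)OC | intermediate
7 | methyl 2,4-bis(methoxymethoxy)-6-pentylbenzoate | CCCCCc1cc(OCOC)cc(OCOC)c1C(=O)OC | intermediate
8 | 2,4-bis(methoxymethoxy)-6-pentylbenzoic acid | CCCCCc1cc(OCOC)cc(OCOC)c1C(=O)O | intermediate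
9 | benzyl 2,4-bis(methoxymethoxy)-6-pentylbenzoate | CCCCCc1cc(OCOC)cc(OCOC)c1C(=O)OCc1ccccc1 | intermediate
10 | benzyl 2,4-dihydroxy-6-pentylbenzoate (benzyl olivetolate) | CCCCCc1cc(O)cc(O)c1C(=O)OCc1ccccc1 | intermediate
11 | methyl 2,4-dihydroxy-6-methylbenzoate (methyl orsellinate) | COC(=O)c1c(C)cc(O)cc1O | starting material
12 | methyl 2-hydroxy-4-methoxy-6-methylbenzoate (methyl everninate) | COC(=O)c1c(C)cc(OC)cc1O | intermediate
13 | methyl 2-(benzyloxy)-4-methoxy-6-methylbenzoate | COC(=O)c1c(C)cc(OC)cc1OCc1ccccc1 | intermediate
14 | 2-(benzyloxy)-4-methoxy-6-methylbenzoic acid | Cc1cc(OC)cc(OCc2ccccc2)c1C(=O)O | intermediate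
15 | 2-(benzyloxy)-4-methoxy-6-methylbenzoic trifluoroacetic anhydride | Cc1cc(OC)cc(OCc2ccccc2)c1C(=O)OC(=O)C(F)(F)F | intermediate (not isolated)
16 | benzyl 4-{[2-(benzyloxy)-4-methoxy-6-methylbenzoyl]oxy}-2-hydroxy-6-pentylbenzoate | CCCCCc1cc(OC(=O)c2c(C)cc(OC)cc2OCc2ccccc2)cc(O)c1C(=O)OCc1ccccc1 | intermediate
17 | 4-[(2-hydroxy-4-methoxy-6-methylbenzoyl)oxy]-2-hydroxy-6-pentylbenzoic acid (CNP0313373.0, achiral) | CCCCCc1cc(OC(=O)c2c(C)cc(OC)cc2O)cc(O)c1C(=O)O | target

**Step count**
Total steps: 11. Longest linear sequence: 8 (steps 1–6, 10, 11); steps 7–9 form the three-step side branch.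

**Steps most likely to fail, with fallbacks**

Step 2 (aromatisation). One equivalent of bromine can leave starting material and also give ring-brominated resorcylates. The fallback sets out from 4 and over-brominates on purpose: Br2 (3 equiv) in AcOH at rt aromatises and brominates both free ring positions, giving methyl 3,5-dibromo-2,4-dihydroxy-6-pentylbenzoate F1 as one well-defined arene. Reductive debromination (H2, Pd/C, NaOAc, MeOH, rt) then comes back to the route at 6.

Step 4 (saponification of the doubly ortho-substituted ester). The ester may react only sluggishly, and forcing it risks loss of material. The fallback avoids the ester exchange by carrying the benzyl ester from the start, and sets out from 2. Commercial dibenzyl malonate with NaOBn (from NaH/BnOH) in THF at reflux gives the Michael adduct dibenzyl 2-(2-oxononan-4-yl)propanedioate F2, which cyclises in the same flask to benzyl 2,4-dioxo-6-pentylcyclohexane-1-carboxylate F3. Bromination (Br2, DMF, 0 °C, NaOAc buffer) gives benzyl 3-bromo-2,4-dioxo-6-pentylcyclohexane-1-carboxylate F4, which on warming to 80 °C loses HBr and comes back to the route at 10, bypassing 6–9. It is not the main route because this benzyl variant is less established and the benzyl ester may not survive HBr at 80 °C.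

Step 10 (depside coupling). The acid is hindered, and the acidic medium can cause debenzylation or acylation at the wrong site. The fallback sets out from 14 and uses a preformed, isolated acyl donor under basic conditions. Oxalyl chloride with cat. DMF in CH2Cl2 gives 2-(benzyloxy)-4-methoxy-6-methylbenzoyl chloride F5. Adding it to 10 with pyridine and cat. DMAP in CH2Cl2 at 0 °C acylates the more acidic, non-chelated 4-OH and comes back to the route at 16.

**Further compounds**
F1 | step 2 | methyl 3,5-dibromo-2,4-dihydroxy-6-pentylbenzoate | CCCCCc1c(Br)c(O)c(Br)c(O)c1C(=O)OC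
F2 | step 4 | dibenzyl 2-(2-oxononan-4-yl)propanedioate | CCCCCC(CC(C)=O)C(C(=O)OCc1ccccc1)C(=O)OCc1ccccc1
F3 | step 4 | benzyl 2,4-dioxo-6-pentylcyclohexane-1-carboxylate | CCCCCC1CC(=O)CC(=O)C1C(=O)OCc1ccccc1
F4 | step 4 | benzyl 3-bromo-2,4-dioxo-6-pentylcyclohexane-1-carboxylate | CCCCCC1CC(=O)C(Br)C(=O)C1C(=O)OCc1ccccc1
F5 | step 10 | 2-(benzyloxy)-4-methoxy-6-methylbenzoyl chloride | Cc1cc(OC)cc(OCc2ccccc2)c1C(Cl)=O
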